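The target is divided at C9–C11 into an allyl donor (rings D and E) and a C9 nucleophile (rings A and B). Ring A (C1–C5 and C10) is never closed as a six-membered ring: its C3 stereocentre, the C4 gem-dimethyl group and the C10 methyl group are bought as the cyclopentane of camphoric acid. In the key step an oxolanylium ion ionises at C5, the C10–C4 bond migrates to C5 (cyclopentane to ring A), and the resulting C10 cation is trapped by a β-keto ester enol to close ring B; C5, C9 and C10 are set in this one operation under control of C3 and the C5 carbinol. The precursor is a cyclopentyl 6-hydroxy-3-oxohexanoate.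

Key step: step 7

Remark on numbering: ring A = C1, C2, C3, C4, C5, C10; ring B = C5–C10; C11 and C12 link C9 to C13; ring D = C13–C18; ring E = C17–C22. Methyl groups sit on C4 (two), C8, C10, C17, C19 and C20, hydroxyls on C3 and C20. In rings A/B, β is the face of the C10 methyl; in rings D/E, β is the face of the C17 methyl.

Assumption: the sense of induction of the carbene catalyst in step 12 is taken as written; if it proves opposite, its mirror image is used.

**Rings A and B**

Step 1
Reactants: 1 (1R,3S)-camphoric anhydride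
Product: 2 (1R,3S)-3-[methoxy(methyl)carbamoyl]-1,2,2-trimethylcyclopentane-1-carboxylic acid
Conditions: MeNHOMe·HCl (1.2 equiv), Et3N (2.5 equiv), 4-(dimethylamino)pyridine (5 mol %), CH2Cl2, 0 °C → rt; aq. HCl
Reagents that add atoms: N,O-dimethylhydroxylamine hydrochloride, CNOC.Cl
Why: Regioselective aminolysis of the cyclic anhydride at the less hindered carbonyl (the one on the CH carbon) gives the Weinreb amide and leaves the tertiary acid free; no stereocentre is touched.

Step 2
Reactants: 2 (1R,3S)-3-[methoxy(methyl)carbamoyl]-1,2,2-trimethylcyclopentane-1-carboxylic acid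
Product: 3 (1R,3S)-3-acetyl-1,2,2-trimethylcyclopentane-1-carboxylic acid
Conditions: MeMgBr (3.2 equiv), THF, −20 → 0 °C; 1 M HCl
Reagents that add atoms: methylmagnesium bromide, C[Mg]Br
Why: Weinreb ketone synthesis; the carboxylate is inert and the chelated adduct collapses only on work-up, so one methyl adds and the α-stereocentre is not enolised.

Step 3
Reactants: 3 (1R,3S)-3-acetyl-1,2,2-trimethylcyclopentane-1-carboxylic acid
Product: 4 (1R,3S)-3-acetoxy-1,2,2-trimethylcyclopentane-1-carboxylic acid
Conditions: mCPBA (2 equiv), Na2HPO4, CH2Cl2, 40 °C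
Reagents that add atoms: 3-chloroperoxybenzoic acid, OOC(=O)c1cccc(Cl)c1
Why: Baeyer–Villiger oxidation; the secondary ring carbon migrates in preference to methyl and with retention, so the future C3 receives its oxygen in the (S) configuration (3β in ring A).

Step 4
Reactants: 4 (1R,3S)-3-acetoxy-1,2,2-trimethylcyclopentane-1-carboxylic acid, 5 3-ethoxy-3-oxopropylzinc bromide
Product: 7 ethyl 4-[(1R,3S)-3-acetoxy-1,2,2-trimethylcyclopentyl]-4-oxobutanoate, via acid chloride 6 (not isolated)
Conditions: (COCl)2, N,N-dimethylformamide (cat.), CH2Cl2, rt, evaporate; then 5 (1.3 equiv), Pd(PPh3)4 (5 mol %), THF, 0 °C → rt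
Reagents that add atoms: none
Why: Acid chloride formation followed by palladium-catalysed Negishi-type acylation of the alkylzinc halide, which tolerates both esters and stops at the ketone even at this tertiary acyl centre.

Step 5
Reactants: 7 ethyl 4-[(1R,3S)-3-acetoxy-1,2,2-trimethylcyclopentyl]-4-oxobutanoate
Product: 9 (5S)-5-[(1R,3S)-3-acetoxy-1,2,2-trimethylcyclopentyl]oxolan-2-one, via hydroxy ester 8 (not isolated)
Conditions: (R)-1-methyl-3,3-diphenyltetrahydro-1H,3H-pyrrolo[1,2-c][1,3,2]oxazaborole (20 mol %), BH3·SMe2 (1.0 equiv), THF, −20 °C; MeOH; then p-toluenesulfonic acid monohydrate (10 mol %), toluene, 60 °C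
Reagents that add atoms: none
Why: Corey–Bakshi–Shibata reduction; the oxazaborolidine distinguishes the tertiary-alkyl flank from the primary-alkyl flank, so the (R)-catalyst should give the (S)-carbinol at C5 under reagent control, and acid then closes the γ-lactone.

Step 6
Reactants: 9 (5S)-5-[(1R,3S)-3-acetoxy-1,2,2-trimethylcyclopentyl]oxolan-2-one
Product: 10 methyl (6S)-6-[(1R,3S)-3-acetoxy-1,2,2-trimethylcyclopentyl]-6-hydroxy-3-oxohexanoate (drawn open-chain; a ring–chain mixture with its cyclic hemiketal is expected)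
Conditions: LDA (2.3 equiv), MeOAc (2.3 equiv), THF, −78 °C; add 9, −78 °C; AcOH quench at −78 °C
Reagents that add atoms: methyl acetate, COC(C)=O
Why: Crossed Claisen addition of the ester enolate to the γ-lactone, which should be more electrophilic than the hindered secondary acetate; C5 is untouched and its oxygen is now placed 1,4 to the new ketone.

Step 7
Reactants: 10 methyl (6S)-6-[(1R,3S)-3-acetoxy-1,2,2-trimethylcyclopentyl]-6-hydroxy-3-oxohexanoate
Product: 13 methyl (1R,4aR,6S,8aS)-6-acetoxy-5,5,8a-trimethyl-2-oxodecahydronaphthalene-1-carboxylate (3β-OAc, 5α-H, 9α-H, 10β-Me, 8-oxo, CO2Me on C9), via oxolanylium ion 11 (not isolated), via cyclohexyl cation 12 (not isolated)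
Conditions: CF3SO3H (30 mol %), (CF3)2CHOH, 0 → 40 °C; aq. NaHCO3
Reagents that add atoms: none
Why: Proposed new method: acid converts 10 through its hemiketal into the oxolanylium ion 11, whose C5–O bond heterolyses with synchronous anti 1,2-shift of the C10–C4 bond (the strained bond between two fully substituted carbons), expanding the cyclopentane to the cyclohexyl cation 12, which is then attacked at C10 by the enol carbon C9 of the released β-keto ester. The closest known reactions are the solvolytic Wagner–Meerwein ring expansion of cyclopentylcarbinyl sulfonates, the acid- or SnCl4-mediated cyclisation of 2,6,6-trimethylcyclohexenyl β-keto esters through the same kind of C10 cation, and the Petasis–Ferrier O-to-C transposition; here the leaving group is a neutral ketone oxygen. Ring A is not closed by a cyclisation but grows from five to six atoms by the shift, while ring B closes by attack of the enol on the cation through a six-membered chair transition state (6-endo with respect to the enol double bond). C5 is set by inversion at the carbinol carbon fixed in step 5, C10 by attack cis to the C5 hydrogen with the C3 acetoxy group equatorial, and C9 by equilibration of the β-keto ester to the equatorial ester. The step needs migration of C4 rather than C1 or methyl, which the higher migratory aptitude of the quaternary carbon and the relief of vicinal-quaternary strain should secure, and C- rather than O-capture of the cation, which is secured because O-capture only regenerates an oxocarbenium ion that reopens. Loss of a proton to the C5=C10 alkene is tolerated, since the acid returns it to 12, at some cost to the C5 relay.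

**Rings D and E**

Step 8
Reactants: 14 but-3-en-1-ylmagnesium bromide, 15 methacrolein
Product: 17 (±)-2-methylhept-6-enal, via silyl enol ether 16 (not isolated)
Conditions: CuBr·SMe2 (5 mol %), Me3SiCl (1.2 equiv), THF, −78 °C; then 1 M HCl, rt
Reagents that add atoms: none
Why: Copper-catalysed 1,4-addition of the Grignard reagent to the enal, with Me3SiCl trapping the enolate; the stereocentre is racemic and becomes prochiral in step 10.

Step 9
Reactants: 17 (±)-2-methylhept-6-enal, 18 methyl vinyl ketone
Product: 19 (±)-4-methyl-4-(pent-4-en-1-yl)cyclohex-2-en-1-one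
Conditions: H2SO4 (cat.), toluene, 50 °C, then reflux with water separation
Reagents that add atoms: none
Why: Robinson annulation (Michael addition of the α-branched aldehyde enol, then aldol condensation) builds the 4,4-disubstituted cyclohexenone with the future C17 as its quaternary carbon.

Step 10
Reactants: 19 (±)-4-methyl-4-(pent-4-en-1-yl)cyclohex-2-en-1-one
Product: 20 4-methyl-4-(pent-4-en-1-yl)cyclohexa-2,5-dien-1-one
Conditions: DDQ (1.5 equiv), dioxane, reflux
Reagents that add atoms: none
Why: Quinone dehydrogenation of the enone gives the cross-conjugated dienone, in which the quaternary carbon is a prochiral centre flanked by two enantiotopic enone arms; the isolated alkene is inert.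

Step 11
Reactants: 20 4-methyl-4-(pent-4-en-1-yl)cyclohexa-2,5-dien-1-one
Product: 21 4-(1-methyl-4-oxocyclohexa-2,5-dien-1-yl)butanal
Conditions: OsO4 (2 mol %), NaIO4 (4 equiv), 2,6-lutidine, dioxane–H2O (3:1), rt
Reagents that add atoms: sodium periodate (terminal oxidant, source of the aldehyde oxygen through OsO4), [Na+].[O-]I(=O)(=O)=O
Why: Lemieux–Johnson cleavage; OsO4 should dihydroxylate the electron-rich monosubstituted alkene much faster than the electron-poor dienone double bonds, and periodate cleaves the diol.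

Step 12
Reactants: 21 4-(1-methyl-4-oxocyclohexa-2,5-dien-1-yl)butanal
Product: 22 (4aS,8aR)-4a-methyl-3,4,4a,8a-tetrahydronaphthalene-1,7(2H,8H)-dione (cis-fused)
Conditions: (5aR,10bS)-2-(pentafluorophenyl)-5a,10b-dihydro-4H,6H-indeno[2,1-b][1,2,4]triazolo[4,3-d][1,4]oxazin-2-ium tetrafluoroborate (20 mol %), KN(SiMe3)2 (20 mol %), toluene, rt
Reagents that add atoms: none
Why: Desymmetrising intramolecular Stetter reaction; the carbene-derived acyl anion equivalent adds 6-exo-trig to one of the two enantiotopic enone β-carbons, the chiral catalyst choosing the arm and so setting quaternary C17, while the tether enforces the cis C18–H.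

Step 13
Reactants: 22 (4aS,8aR)-4a-methyl-3,4,4a,8a-tetrahydronaphthalene-1,7(2H,8H)-dione
Product: 23 (4a'S,8a'R)-4a'-methyl-3',4',4a',8a'-tetrahydro-2'H-spiro[1,3-dioxolane-2,1'-naphthalen]-7'(8'H)-one
Conditions: Me3SiOCH2CH2OSiMe3 (1.5 equiv), Me3SiOSO2CF3 (5 mol %), CH2Cl2, −78 → −20 °C
Reagents that add atoms: 1,2-bis(trimethylsilyloxy)ethane, C[Si](C)(C)OCCO[Si](C)(C)C
Why: Chemoselective ketalisation; the saturated C13 ketone should react far faster than the conjugated enone carbonyl under silyl triflate catalysis.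

Step 14
Reactants: 23 (4a'S,8a'R)-4a'-methyl-3',4',4a',8a'-tetrahydro-2'H-spiro[1,3-dioxolane-2,1'-naphthalen]-7'(8'H)-one
Product: 24 (4a'S,8'R,8a'R)-4a',8'-dimethyl-3',4',4a',8a'-tetrahydro-2'H-spiro[1,3-dioxolane-2,1'-naphthalen]-7'(8'H)-one
Conditions: LDA (1.1 equiv), THF, −78 °C; MeI (3 equiv), −78 → −30 °C
Reagents that add atoms: iodomethane, CI
Why: Kinetic α'-enolate alkylation; the enone can be deprotonated only at C19 (its γ-carbon is quaternary), and methyl iodide should enter from the convex β face, anti to the ring D carbons and the C13 ketal, placing the C19 methyl cis to the C17 methyl and the C18 hydrogen.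

Step 15
Reactants: 24 (4a'S,8'R,8a'R)-4a',8'-dimethyl-3',4',4a',8a'-tetrahydro-2'H-spiro[1,3-dioxolane-2,1'-naphthalen]-7'(8'H)-one
Product: 25 (4a'S,8'R,8a'R)-4a',8'-dimethyloctahydro-2'H-spiro[1,3-dioxolane-2,1'-naphthalen]-7'(8'H)-one
Conditions: H2 (1 atm), 10% Pd/C, EtOAc, rt
Reagents that add atoms: none
Why: Heterogeneous hydrogenation of the disubstituted enone double bond; no stereocentre is formed and the neutral conditions leave the epimerisable C19 untouched.

Step 16
Reactants: 25 (4a'S,8'R,8a'R)-4a',8'-dimethyloctahydro-2'H-spiro[1,3-dioxolane-2,1'-naphthalen]-7'(8'H)-one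
Product: 26 (4a'S,7'R,8'R,8a'R)-4a',7',8'-trimethyloctahydro-2'H-spiro[1,3-dioxolane-2,1'-naphthalen]-7'-ol
Conditions: methylaluminium bis(2,6-di-tert-butyl-4-methylphenoxide) (3 equiv, from AlMe3 and the phenol, toluene), then MeLi (3 equiv), toluene, −78 °C; 1 M HCl
Reagents that add atoms: methyllithium, [Li]C
Why: Lewis acid-directed carbonyl addition; the bulky aluminium phenoxide binds the ketone oxygen on the equatorial side and should force methyllithium to attack axially (β face of the chair that has the C19 methyl equatorial), giving the 20β-methyl and the 20α-hydroxyl.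

Step 17
Reactants: 26 (4a'S,7'R,8'R,8a'R)-4a',7',8'-trimethyloctahydro-2'H-spiro[1,3-dioxolane-2,1'-naphthalen]-7'-ol
Product: 27 (4aS,7R,8R,8aR)-7-hydroxy-4a,7,8-trimethyloctahydronaphthalen-1(2H)-one
Conditions: pyridinium p-toluenesulfonate (20 mol %), acetone–H2O (10:1), 55 °C
Reagents that add atoms: water, O
Why: Mild acid-catalysed ketal hydrolysis frees the C13 ketone without dehydrating the tertiary alcohol; C18 should stay cis-fused because the trans-fused epimer would put the C17 and C19 methyl groups 1,3-diaxial.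

Step 18
Reactants: 27 (4aS,7R,8R,8aR)-7-hydroxy-4a,7,8-trimethyloctahydronaphthalen-1(2H)-one
Product: 29 bis(methyl carbonate) of (4aS,7R,8R,8aR)-1-ethenyl-4a,7,8-trimethyldecahydronaphthalene-1,7-diol (C13 epimers), via vinyl diol 28 (not isolated)
Conditions: CH2=CHMgBr (3 equiv), LaCl3·2LiCl (1 equiv), THF, −78 → 0 °C; then ClCO2Me (4 equiv), 0 °C → rt
Reagents that add atoms: vinylmagnesium bromide, C=C[Mg]Br; methyl chloroformate, COC(Cl)=O
Why: Grignard 1,2-addition (the lanthanum salt suppresses enolisation) and in situ O-acylation of both tertiary alkoxides; the new C13 carbinol centre is erased in step 19, and the C20 carbonate serves as protecting group.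

**Union and end game**

Step 19
Reactants: 13 methyl (1R,4aR,6S,8aS)-6-acetoxy-5,5,8a-trimethyl-2-oxodecahydronaphthalene-1-carboxylate, 29 bis(methyl carbonate) of the vinyl diol
Product: 30 coupled keto ester: 3β-acetoxy-8-oxo ring A/B unit with 9β-CO2Me and the 9α-C11H2–C12H=C13 chain, (12E) with C11 cis to C14, C20 as methyl carbonate
Conditions: Pd(PPh3)4 (5 mol %), THF, 50 °C
Reagents that add atoms: none
Why: Tsuji–Trost allylic alkylation; zerovalent palladium ionises the tertiary allylic carbonate, the released methoxide deprotonates the β-keto ester, and the enolate attacks the unsubstituted terminus C11 of the π-allyl complex, whose bulkier C18 branch sits syn so that the (12E)-alkene should result; O-allylation is reversible under the catalyst, and the C9 configuration (allyl expected anti to the C10 methyl) is erased in step 20.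

Step 20
Reactants: 30 coupled keto ester
Product: 32 3β,20α-dihydroxy 8-ketone (9α-H, side chain 9β, (12E)), via acetate ketone 31 (not isolated)
Conditions: LiCl (6 equiv), H2O (4 equiv), DMSO, 150 °C; then K2CO3, MeOH, 40 °C
Reagents that add atoms: none
Why: Krapcho dealkoxycarbonylation (chloride attacks the methyl groups of the ester and of the carbonate, then CO2 is lost), followed by methanolysis of the acetate; under the basic conditions C9 should equilibrate to the equatorial side chain.

Step 21
Reactants: 32 3β,20α-dihydroxy 8-ketone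
Product: 33 3β,20α-dihydroxy 8-methylidene compound (C8=CH2)
Conditions: Ph3PCH3Br (6 equiv), KOt-Bu (5.8 equiv), toluene, 90 °C
Reagents that add atoms: methyltriphenylphosphonium bromide, C[P+](c1ccccc1)(c1ccccc1)c1ccccc1.[Br-]
Why: Wittig methylenation of the C8 ketone with excess ylide, the two hydroxyls being carried as alkoxides; C9 stays in its favoured configuration.

Step 22
Reactants: 33 3β,20α-dihydroxy 8-methylidene compound
Product: 34 target diol CNP0338143.1
Conditions: H2 (3 atm), RhCl(PPh3)3 (10 mol %), toluene–EtOH (1:1), rt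
Reagents that add atoms: none
Why: Homogeneous hydrogenation; the rhodium catalyst should reduce the 1,1-disubstituted exocyclic alkene much faster than the trisubstituted C12=C13 alkene, and hydrogen should arrive at the equatorial α face of C8 because the axial C10 methyl blocks the β face, giving the axial 8β-methyl.

**Compound list**

1 | (1R,3S)-camphoric anhydride, (1R,5S)-1,8,8-trimethyl-3-oxabicyclo[3.2.1]octane-2,4-dione | O=C1OC(=O)[C@]2(C)CC[C@H]1C2(C)C | starting material
2 | (1R,3S)-3-[methoxy(methyl)carbamoyl]-1,2,2-trimethylcyclopentane-1-carboxylic acid | CON(C)C(=O)[C@H]1CC[C@@](C)(C(O)=O)C1(C)C | intermediate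
3 | (1R,3S)-3-acetyl-1,2,2-trimethylcyclopentane-1-carboxylic acid | CC(=O)[C@H]1CC[C@@](C)(C(O)=O)C1(C)C | intermediate
4 | (1R,3S)-3-acetoxy-1,2,2-trimethylcyclopentane-1-carboxylic acid | CC(=O)O[C@H]1CC[C@@](C)(C(O)=O)C1(C)C | intermediate
5 | 3-ethoxy-3-oxopropylzinc bromide | CCOC(=O)CC[Zn]Br | starting material
6 | (1R,3S)-3-acetoxy-1,2,2-trimethylcyclopentane-1-carbonyl chloride | CC(=O)O[C@H]1CC[C@@](C)(C(Cl)=O)C1(C)C | intermediate
7 | ethyl 4-[(1R,3S)-3-acetoxy-1,2,2-trimethylcyclopentyl]-4-oxobutanoate | CCOC(=O)CCC(=O)[C@]1(C)CC[C@H](OC(C)=O)C1(C)C | intermediate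
8 | ethyl (4S)-4-[(1R,3S)-3-acetoxy-1,2,2-trimethylcyclopentyl]-4-hydroxybutanoate | CCOC(=O)CC[C@H](O)[C@]1(C)CC[C@H](OC(C)=O)C1(C)C | intermediate
9 | (5S)-5-[(1R,3S)-3-acetoxy-1,2,2-trimethylcyclopentyl]oxolan-2-one | O=C1CC[C@H](O1)[C@]2(C)CC[C@H](OC(C)=O)C2(C)C | intermediate
10 | methyl (6S)-6-[(1R,3S)-3-acetoxy-1,2,2-trimethylcyclopentyl]-6-hydroxy-3-oxohexanoate | COC(=O)CC(=O)CC[C@H](O)[C@]1(C)CC[C@H](OC(C)=O)C1(C)C | intermediate
11 | (5S)-5-[(1R,3S)-3-acetoxy-1,2,2-trimethylcyclopentyl]-2-(2-methoxy-2-oxoethyl)-4,5-dihydro-3H-furan-1-ium | COC(=O)CC1=[O+][C@@H](CC1)[C@]2(C)CC[C@H](OC(C)=O)C2(C)C | intermediate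
12 | 4-acetoxy-2-(5-methoxy-3,5-dioxopentyl)-1,3,3-trimethylcyclohexylium (C10 cation; 3β-OAc, 5α-H) | COC(=O)CC(=O)CC[C@@H]1[C+](C)CC[C@H](OC(C)=O)C1(C)C | intermediate
13 | methyl (1R,4aR,6S,8aS)-6-acetoxy-5,5,8a-trimethyl-2-oxodecahydronaphthalene-1-carboxylate | COC(=O)[C@H]1C(=O)CC[C@H]2C(C)(C)[C@@H](OC(C)=O)CC[C@]12C | intermediate
14 | but-3-en-1-ylmagnesium bromide | C=CCC[Mg]Br | starting material
15 | methacrolein | C=C(C)C=O | starting material
16 | trimethyl[(2-methylhepta-1,6-dien-1-yl)oxy]silane | C=CCCCC(C)=CO[Si](C)(C)C | intermediate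
17 | (±)-2-methylhept-6-enal | C=CCCCC(C)C=O | intermediate
18 | methyl vinyl ketone | CC(=O)C=C | starting material
19 | (±)-4-methyl-4-(pent-4-en-1-yl)cyclohex-2-en-1-one | C=CCCCC1(C)CCC(=O)C=C1 | intermediate
20 | 4-methyl-4-(pent-4-en-1-yl)cyclohexa-2,5-dien-1-one | C=CCCCC1(C)C=CC(=O)C=C1 | intermediate
21 | 4-(1-methyl-4-oxocyclohexa-2,5-dien-1-yl)butanal | O=CCCCC1(C)C=CC(=O)C=C1 | intermediate
22 | (4aS,8aR)-4a-methyl-3,4,4a,8a-tetrahydronaphthalene-1,7(2H,8H)-dione | C1[C@H]2C(=O)CCC[C@@]2(C)C=CC1=O | intermediate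
23 | (4a'S,8a'R)-4a'-methyl-3',4',4a',8a'-tetrahydro-2'H-spiro[1,3-dioxolane-2,1'-naphthalen]-7'(8'H)-one | C1[C@H]2C3(OCCO3)CCC[C@@]2(C)C=CC1=O | intermediate
24 | (4a'S,8'R,8a'R)-4a',8'-dimethyl-3',4',4a',8a'-tetrahydro-2'H-spiro[1,3-dioxolane-2,1'-naphthalen]-7'(8'H)-one | C[C@@H]1[C@H]2C3(OCCO3)CCC[C@@]2(C)C=CC1=O | intermediate
25 | (4a'S,8'R,8a'R)-4a',8'-dimethyloctahydro-2'H-spiro[1,3-dioxolane-2,1'-naphthalen]-7'(8'H)-one | C[C@@H]1[C@H]2C3(OCCO3)CCC[C@@]2(C)CCC1=O | intermediate
26 | (4a'S,7'R,8'R,8a'R)-4a',7',8'-trimethyloctahydro-2'H-spiro[1,3-dioxolane-2,1'-naphthalen]-7'-ol | C[C@@H]1[C@H]2C3(OCCO3)CCC[C@@]2(C)CC[C@@]1(C)O | intermediate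
27 | (4aS,7R,8R,8aR)-7-hydroxy-4a,7,8-trimethyloctahydronaphthalen-1(2H)-one | C[C@@H]1[C@H]2C(=O)CCC[C@@]2(C)CC[C@@]1(C)O | intermediate
28 | (4aS,7R,8R,8aR)-1-ethenyl-4a,7,8-trimethyldecahydronaphthalene-1,7-diol (C1 epimers; formed as its magnesium alkoxide) | C[C@@H]1[C@H]2C(O)(C=C)CCC[C@@]2(C)CC[C@@]1(C)O | intermediate
29 | bis(methyl carbonate) of 28 | C[C@@H]1[C@H]2C(C=C)(OC(=O)OC)CCC[C@@]2(C)CC[C@@]1(C)OC(=O)OC | intermediate
30 | coupled keto ester (3β-OAc, 8-oxo, 9β-CO2Me, 9α-allyl chain, (12E), 20-O-methyl carbonate) | C[C@@H]1[C@H]2/C(=C/C[C@]3(C(=O)OC)C(=O)CC[C@H]4C(C)(C)[C@@H](OC(C)=O)CC[C@]34C)CCC[C@@]2(C)CC[C@@]1(C)OC(=O)OC | intermediate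
31 | 3β-acetoxy-20α-hydroxy 8-ketone (9α-H, (12E)) | C[C@@H]1[C@H]2/C(=C/C[C@H]3C(=O)CC[C@H]4C(C)(C)[C@@H](OC(C)=O)CC[C@]34C)CCC[C@@]2(C)CC[C@@]1(C)O | intermediate
32 | 3β,20α-dihydroxy 8-ketone (9α-H, (12E)) | C[C@@H]1[C@H]2/C(=C/C[C@H]3C(=O)CC[C@H]4C(C)(C)[C@@H](O)CC[C@]34C)CCC[C@@]2(C)CC[C@@]1(C)O | intermediate
33 | 3β,20α-dihydroxy 8-methylidene compound | C[C@@H]1[C@H]2/C(=C/C[C@H]3C(=C)CC[C@H]4C(C)(C)[C@@H](O)CC[C@]34C)CCC[C@@]2(C)CC[C@@]1(C)O | intermediate
34 | CNP0338143.1 (3β,20α-diol; 5α-H, 8β-Me, 9α-H, 10β-Me; (12E); 17β-Me, 18β-H, 19β-Me, 20β-Me) | C[C@@H]1[C@H]2/C(=C/C[C@H]3[C@@H](C)CC[C@H]4C(C)(C)[C@@H](O)CC[C@]34C)CCC[C@@]2(C)CC[C@@]1(C)O | target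

**Step count and risk**

Total step count: 22. Longest linear sequence: 15 steps (steps 8–18, then 19–22); the ring A/B branch is 7 steps (1–7).

Steps most likely to fail:

1. Step 7 (proposed new method). The oxolanylium ion may not ionise at C5, a group other than C4 may migrate, or the C5 relay may be lost through elimination and reprotonation before ring B closes. The fallback sets out from acid chloride 6 and returns at 13, using known chemistry throughout. Negishi acylation of 6 with 2-cyanoethylzinc bromide (Pd(PPh3)4) gives 4-[(1R,3S)-3-acetoxy-1,2,2-trimethylcyclopentyl]-4-oxobutanenitrile F1. NaBH4 in MeOH gives the hydroxy nitrile F2 (either carbinol epimer serves), and MsCl/Et3N gives its mesylate F3. Buffered solvolysis (2,6-lutidine, aqueous (CF3)2CHOH, 50 °C) is the classical Wagner–Meerwein ring expansion of a neopentyl-type secondary sulfonate with loss of a proton; it should give 3-[(5S)-5-acetoxy-2,6,6-trimethylcyclohex-1-en-1-yl]propanenitrile F4, so ring A still arises from the cyclopentane. A Blaise reaction (Zn, BrCH2CO2Me, THF, reflux; aq. HCl) gives methyl 5-[(5S)-5-acetoxy-2,6,6-trimethylcyclohex-1-en-1-yl]-3-oxopentanoate F5, and the established SnCl4 cyclisation of such monocyclic β-keto esters (CH2Cl2, −20 °C) closes ring B to 13. Here C5 and C10 are controlled by C3 alone, so a ring-fusion diastereomer would have to be separated.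

2. Step 12. The aliphatic acyl anion equivalent may close the six-membered carbocycle slowly, and the two enantiotopic enone arms may be poorly discriminated. The fallback sets out from aldehyde 21 and returns at 22. NH2OH·HCl/NaOAc gives 4-(1-methyl-4-oxocyclohexa-2,5-dien-1-yl)butanal oxime F6, and CF3CO3H (Na2HPO4 buffer) oxidises it to 4-methyl-4-(4-nitrobutyl)cyclohexa-2,5-dien-1-one F7. A bifunctional cinchona thiourea, 1-[3,5-bis(trifluoromethyl)phenyl]-3-(6'-methoxycinchonan-9-yl)thiourea, then catalyses the desymmetrising intramolecular nitro-Michael addition (C13 onto C18) to the cis-fused 4a-methyl-1-nitro-1,2,3,4,4a,8a-hexahydronaphthalen-7(8H)-one F8. A reductive Nef reaction (TiCl3, NH4OAc buffer) converts the nitro carbon into the C13 ketone of 22.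

3. Step 19. The π-allyl complex may undergo β-hydride elimination to a diene before the congested C9 enolate attacks, or allylation may stop at oxygen.

**Further compounds**

F1 | step 7 | 4-[(1R,3S)-3-acetoxy-1,2,2-trimethylcyclopentyl]-4-oxobutanenitrile | N#CCCC(=O)[C@]1(C)CC[C@H](OC(C)=O)C1(C)C
F2 | step 7 | 4-[(1R,3S)-3-acetoxy-1,2,2-trimethylcyclopentyl]-4-hydroxybutanenitrile (carbinol epimers) | N#CCCC(O)[C@]1(C)CC[C@H](OC(C)=O)C1(C)C
F3 | step 7 | methanesulfonate of F2 | CS(=O)(=O)OC(CCC#N)[C@]1(C)CC[C@H](OC(C)=O)C1(C)C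
F4 | step 7 | 3-[(5S)-5-acetoxy-2,6,6-trimethylcyclohex-1-en-1-yl]propanenitrile | N#CCCC1=C(C)CC[C@H](OC(C)=O)C1(C)C
F5 | step 7 | methyl 5-[(5S)-5-acetoxy-2,6,6-trimethylcyclohex-1-en-1-yl]-3-oxopentanoate | COC(=O)CC(=O)CCC1=C(C)CC[C@H](OC(C)=O)C1(C)C
F6 | step 12 | 4-(1-methyl-4-oxocyclohexa-2,5-dien-1-yl)butanal oxime | ON=CCCCC1(C)C=CC(=O)C=C1
F7 | step 12 | 4-methyl-4-(4-nitrobutyl)cyclohexa-2,5-dien-1-one | [O-][N+](=O)CCCCC1(C)C=CC(=O)C=C1
F8 | step 12 | cis-fused 4a-methyl-1-nitro-1,2,3,4,4a,8a-hexahydronaphthalen-7(8H)-one (ring-fusion centres as in 22, C1 epimers) | C1[C@H]2C(CCC[C@@]2(C)C=CC1=O)[N+](=O)[O-]
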